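The oxolane is opened at O1–C2, which uncovers C5–C4(OH)–C3–C9 as a hidden (S)-malic acid in which C4, the tertiary carbinol carbon of the ring, is the α-hydroxy-acid carbon. The key step forms the bond between C4 and the benzylic CH2 by alkylating a malic-acid-derived 2-tert-butyl-1,3-dioxolan-4-one (a temporary ring, self-regeneration of the stereocentre) with the complete, silyl-protected erythro-guaiacylglycerol aryl ether as its benzylic bromide; it joins the two halves and sets the quaternary C4 configuration in one operation. The nucleophile is the dianion of a dioxolanone acid that already holds C3 and the second guaiacyl ring. Hydride reduction and a quinone methide ring closure then give the oxolane.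

Key step: step 15

Remark: the oxolane atoms are called O1, C2 (aryl-bearing), C3 (CH2OH-bearing, exocyclic carbon C9), C4 (carbinol carbon) and C5 (OCH2); the glycerol chain is C7'' (ArCHOH), C8'' (CHOAr), C9'' (CH2OH); aldehyde 2 and bromide 16 are assumed not to be reliably purchasable and are made.

Step 1
Reactants: 1 vanillin
Product: 2 3-methoxy-4-[(triisopropylsilyl)oxy]benzaldehyde
Conditions: TIPSCl, imidazole, DMF, rt
Reagents that add atoms: chlorotriisopropylsilane, CC(C)[Si](Cl)(C(C)C)C(C)C
Why: Imidazole-promoted silyl ether formation at the phenol; the bulky aryl TIPS ether is chosen because it should survive the hydride and amide-base steps and stay in place when the other phenol is unmasked by hydrogenolysis in step 17.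

Step 2
Reactants: 3 methyl vanillate; 4 (R)-4-benzyl-3-(chloroacetyl)oxazolidin-2-one
Product: 5 methyl 4-{2-[(R)-4-benzyl-2-oxooxazolidin-3-yl]-2-oxoethoxy}-3-methoxybenzoate
Conditions: K2CO3, NaI (cat.), acetone, 50 °C
Reagents that add atoms: none
Why: Williamson ether synthesis in which the phenoxide displaces the activated α-halo imide halide (iodide catalysis), so that the C8''–O–aryl bond is in place before any stereocentre exists.

Step 3
Reactants: 5 aryloxyacetyl imide; 2 aldehyde
Product: 7 methyl 4-{[(2R,3S)-1-[(R)-4-benzyl-2-oxooxazolidin-3-yl]-3-hydroxy-3-{3-methoxy-4-[(triisopropylsilyl)oxy]phenyl}-1-oxopropan-2-yl]oxy}-3-methoxybenzoate, via Z-boron enolate 6 (not isolated)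
Conditions: Bu2BOTf, iPr2NEt, CH2Cl2, −78 to 0 °C; then 2, −78 to 0 °C; pH 7 buffer, MeOH, H2O2, 0 °C
Reagents that add atoms: none
Why: Evans syn-aldol reaction through a Zimmerman–Traxler chair on the enolate face away from the auxiliary benzyl group, which should fix C8'' in the required sense (S after step 4) together with a syn C7'' carbinol that is corrected in steps 6 and 7.

Step 4
Reactants: 7 syn-aldol adduct
Product: 8 methyl 4-{[(1S,2S)-1,3-dihydroxy-1-{3-methoxy-4-[(triisopropylsilyl)oxy]phenyl}propan-2-yl]oxy}-3-methoxybenzoate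
Conditions: LiBH4, MeOH (1 equiv), THF, 0 °C
Reagents that add atoms: none
Why: Reductive cleavage of the N-acyl oxazolidinone by LiBH4 should give the 1,3-diol at 0 °C while the electron-rich, deactivated methyl benzoate is left untouched.

Step 5
Reactants: 8 threo diol
Product: 9 methyl 4-{[(1S,2S)-3-[(tert-butyldimethylsilyl)oxy]-1-hydroxy-1-{3-methoxy-4-[(triisopropylsilyl)oxy]phenyl}propan-2-yl]oxy}-3-methoxybenzoate
Conditions: TBSCl, imidazole, CH2Cl2, 0 °C
Reagents that add atoms: tert-butyldimethylsilyl chloride, CC(C)(C)[Si](C)(C)Cl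
Why: Silyl ether formation that is selective for the primary over the secondary benzylic hydroxyl on steric grounds and that places a non-chelating group on C9'' for step 7.

Step 6
Reactants: 9 mono-TBS ether
Product: 10 methyl 4-{[(S)-3-[(tert-butyldimethylsilyl)oxy]-1-{3-methoxy-4-[(triisopropylsilyl)oxy]phenyl}-1-oxopropan-2-yl]oxy}-3-methoxybenzoate
Conditions: Dess–Martin periodinane, NaHCO3, CH2Cl2, 0 °C to rt
Reagents that add atoms: none
Why: Dess–Martin oxidation under buffered, non-basic conditions removes the wrongly configured C7'' carbinol without enolising the adjacent C8'' stereocentre.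

Step 7
Reactants: 10 α-aryloxy ketone
Product: 11 methyl 4-{[(1R,2S)-3-[(tert-butyldimethylsilyl)oxy]-1-hydroxy-1-{3-methoxy-4-[(triisopropylsilyl)oxy]phenyl}propan-2-yl]oxy}-3-methoxybenzoate
Conditions: Zn(BH4)2 (ethereal solution), Et2O, −30 °C
Reagents that add atoms: none
Why: Chelation-controlled (Cram-chelate) ketone reduction in which zinc is held between the carbonyl oxygen and the guaiacyl ether oxygens on C8'' and hydride enters from the side of the C8'' hydrogen, which should give the anti (erythro, 7''R,8''S) alcohol.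

Step 8
Reactants: 11 erythro alcohol
Product: 12 methyl 4-{[(1R,2S)-1,3-bis[(tert-butyldimethylsilyl)oxy]-1-{3-methoxy-4-[(triisopropylsilyl)oxy]phenyl}propan-2-yl]oxy}-3-methoxybenzoate
Conditions: TBSOTf, 2,6-lutidine, CH2Cl2, −78 to 0 °C
Reagents that add atoms: tert-butyldimethylsilyl triflate, CC(C)(C)[Si](C)(C)OS(=O)(=O)C(F)(F)F
Why: Silyl triflate silylation of the hindered secondary benzylic alcohol completes a protecting-group set on this half that fluoride alone removes.

Step 9
Reactants: 12 bis-TBS ester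
Product: 13 (4-{[(1R,2S)-1,3-bis[(tert-butyldimethylsilyl)oxy]-1-{3-methoxy-4-[(triisopropylsilyl)oxy]phenyl}propan-2-yl]oxy}-3-methoxyphenyl)methanol
Conditions: DIBAL-H, CH2Cl2, −78 to 0 °C
Reagents that add atoms: none
Why: DIBAL-H reduction of the methyl benzoate to the benzylic alcohol, to which the silyl ethers are inert.

Step 10
Reactants: 13 benzylic alcohol
Product: 14 4-{[(1R,2S)-1,3-bis[(tert-butyldimethylsilyl)oxy]-1-{3-methoxy-4-[(triisopropylsilyl)oxy]phenyl}propan-2-yl]oxy}-3-methoxybenzyl bromide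
Conditions: CBr4, PPh3, CH2Cl2, 0 °C
Reagents that add atoms: carbon tetrabromide, BrC(Br)(Br)Br
Why: Appel bromination converts the primary benzylic alcohol into the bromide under neutral conditions that should leave the secondary benzylic OTBS ether in place.

Step 11
Reactants: 15 [4-(benzyloxy)-3-methoxyphenyl]methanol
Product: 16 4-(benzyloxy)-3-methoxybenzyl bromide
Conditions: PBr3, Et2O, 0 °C
Reagents that add atoms: phosphorus tribromide, BrP(Br)Br
Why: Nucleophilic substitution of an electron-rich benzylic alcohol via its phosphite ester.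

Step 12
Reactants: 17 diethyl (S)-malate; 16 benzyl bromide
Product: 19 diethyl (2S,3R)-3-[4-(benzyloxy)-3-methoxybenzyl]-2-hydroxysuccinate, via dilithio alkoxide enolate 18 (not isolated)
Conditions: LiHMDS (2.1 equiv), THF, −78 to −20 °C; then 16, −78 to 0 °C; aq. NH4Cl
Reagents that add atoms: none
Why: Fráter–Seebach alkylation in which the chelated alkoxide enolate is benzylated anti to the C–O bond, so that the (S) centre of L-malate (the future C4) should set the future C3 as (3R).

Step 13
Reactants: 19 diethyl ester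
Product: 20 (2S,3R)-3-[4-(benzyloxy)-3-methoxybenzyl]-2-hydroxysuccinic acid
Conditions: KOH, EtOH/H2O, rt; then HCl
Reagents that add atoms: potassium hydroxide, [K+].[OH-]
Why: Mild saponification of both ethyl esters, under which the C3 stereocentre is not expected to epimerise.

Step 14
Reactants: 20 diacid
Product: 21 (R)-3-[4-(benzyloxy)-3-methoxyphenyl]-2-[(2S,4S)-2-tert-butyl-5-oxo-1,3-dioxolan-4-yl]propanoic acid
Conditions: t-BuCHO, TsOH·H2O (cat.), H2SO4 (cat.), pentane, reflux (Dean–Stark)
Reagents that add atoms: pivalaldehyde, CC(C)(C)C=O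
Why: Acid-catalysed acetalisation of the α-hydroxy acid (Seebach dioxolanone formation) should give the five-membered cis-2-tert-butyl-1,3-dioxolan-4-one, whose acetal carbon stores the C4 configuration while the β-carboxyl stays free.

Step 15
Reactants: 21 dioxolanone acid; 14 benzylic bromide
Product: 23 (R)-3-[4-(benzyloxy)-3-methoxyphenyl]-2-[(2S,4S)-4-(4-{[(1R,2S)-1,3-bis[(tert-butyldimethylsilyl)oxy]-1-{3-methoxy-4-[(triisopropylsilyl)oxy]phenyl}propan-2-yl]oxy}-3-methoxybenzyl)-2-tert-butyl-5-oxo-1,3-dioxolan-4-yl]propanoic acid, via dilithio carboxylate enolate 22 (not isolated)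
Conditions: LiHMDS (2.2 equiv), THF, −78 °C; then 14, −78 to −30 °C; cold 0.5 M HCl to pH 3
Reagents that add atoms: none
Why: LiHMDS converts 21 into the dilithio carboxylate enolate 22, whose enolate carbon C4 attacks the benzylic bromide 14 in an SN2 reaction. The closest known reaction type is the Seebach alkylation of malic-acid-derived 2-tert-butyl-1,3-dioxolan-4-ones with benzylic bromides (self-regeneration of stereocentres). No ring is closed in this step; the five-membered dioxolanone, closed by acetalisation in step 14 and absent from the target, is the temporary ring that carries the stereochemical information and is cleaved in step 16. The new quaternary stereocentre C4 is controlled by the acetal tert-butyl group: the electrophile enters the planar enolate on the face opposite to it, where the hydrogen of 21 stood, so the C4–O bond of L-malic acid is carried over with net retention and the new benzyl group ends up cis to the future C3 hydroxymethyl group. The step needs C-alkylation at C4 only and an untouched C3; C3 is alpha to a lithium carboxylate, which LiHMDS does not deprotonate, and 14 has no acidic C–H and no electrophilic site other than the bromide.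

Step 16
Reactants: 23 alkylated dioxolanone acid
Product: 24 (2S,3S)-2-(4-{[(1R,2S)-1,3-bis[(tert-butyldimethylsilyl)oxy]-1-{3-methoxy-4-[(triisopropylsilyl)oxy]phenyl}propan-2-yl]oxy}-3-methoxybenzyl)-3-[4-(benzyloxy)-3-methoxybenzyl]butane-1,2,4-triol
Conditions: LiAlH4, THF, 0 °C to rt; Rochelle salt
Reagents that add atoms: none
Why: LiAlH4 reduction of the carboxylic acid and of the dioxolanone ester opens the temporary ring, frees the tertiary C4 hydroxyl and the C5 and C9 hydroxymethyl groups, and reduces the released pivalaldehyde to neopentyl alcohol.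

Step 17
Reactants: 24 benzyl ether triol
Product: 25 (2S,3S)-2-(4-{[(1R,2S)-1,3-bis[(tert-butyldimethylsilyl)oxy]-1-{3-methoxy-4-[(triisopropylsilyl)oxy]phenyl}propan-2-yl]oxy}-3-methoxybenzyl)-3-(4-hydroxy-3-methoxybenzyl)butane-1,2,4-triol
Conditions: H2 (1 atm), Pd/C, EtOAc, rt
Reagents that add atoms: none
Why: Hydrogenolysis of the only aryl benzyl ether unmasks the phenol of the ring attached to C2 alone, the silyl ethers and the secondary benzylic C–O bonds being inert under these neutral conditions.

Step 18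
Reactants: 25 phenol triol
Product: 27 the target with its 4-O-TIPS, 7''-O-TBS and 9''-O-TBS ethers still in place (oxolane 2S,3R,4S), via p-quinone methide 26 (not isolated)
Conditions: Ag2O, CH2Cl2, rt, dark
Reagents that add atoms: none
Why: Oxidation of the 4-alkyl-2-methoxyphenol to its p-quinone methide and 5-exo oxa-1,6-addition of the C5 hydroxyl (quinone methide cyclisation, as in oxidative lignan ring closures) forms the O1–C2 bond; the aryl group should settle trans to the C3 hydroxymethyl and C4 benzyl groups (2S), and the C9 and C4 hydroxyls could only close oxetanes.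

Step 19
Reactants: 27 tris-silyl ether
Product: 28 target, (3S,4R,5S)-3-(4-{[(1R,2S)-1,3-dihydroxy-1-(4-hydroxy-3-methoxyphenyl)propan-2-yl]oxy}-3-methoxybenzyl)-5-(4-hydroxy-3-methoxyphenyl)-4-(hydroxymethyl)oxolan-3-ol
Conditions: TBAF, AcOH, THF, 0 °C to rt
Reagents that add atoms: none
Why: Fluoride-induced desilylation of the aryl TIPS ether and both TBS ethers, buffered with acetic acid so that the p-hydroxybenzyl alcohol and the 2-aryloxolane meet neither strong base nor acid.

Compound list
1 | vanillin | COc1cc(C=O)ccc1O | starting material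
2 | 3-methoxy-4-[(triisopropylsilyl)oxy]benzaldehyde | COc1cc(C=O)ccc1O[Si](C(C)C)(C(C)C)C(C)C | intermediate
3 | methyl vanillate | COC(=O)c1ccc(O)c(OC)c1 | starting material
4 | (R)-4-benzyl-3-(chloroacetyl)oxazolidin-2-one | O=C(CCl)N1[C@H](Cc2ccccc2)COC1=O | starting material
5 | methyl 4-{2-[(R)-4-benzyl-2-oxooxazolidin-3-yl]-2-oxoethoxy}-3-methoxybenzoate | COC(=O)c1ccc(OCC(=O)N2[C@H](Cc3ccccc3)COC2=O)c(OC)c1 | intermediate
6 | (Z)-dibutylboron enolate of 5 | CCCCB(CCCC)O/C(N1[C@H](Cc2ccccc2)COC1=O)=C\Oc1ccc(C(=O)OC)cc1OC | intermediate (not isolated)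
7 | (2R,3S) syn-aldol imide | COC(=O)c1ccc(O[C@H]([C@@H](O)c2ccc(O[Si](C(C)C)(C(C)C)C(C)C)c(OC)c2)C(=O)N2[C@H](Cc3ccccc3)COC2=O)c(OC)c1 | intermediate
8 | (1S,2S) threo 1,3-diol | COC(=O)c1ccc(O[C@H]([C@@H](O)c2ccc(O[Si](C(C)C)(C(C)C)C(C)C)c(OC)c2)CO)c(OC)c1 | intermediate
9 | (1S,2S) 9''-O-TBS alcohol | COC(=O)c1ccc(O[C@H]([C@@H](O)c2ccc(O[Si](C(C)C)(C(C)C)C(C)C)c(OC)c2)CO[Si](C)(C)C(C)(C)C)c(OC)c1 | intermediate
10 | (S) α-aryloxy ketone | COC(=O)c1ccc(O[C@@H](CO[Si](C)(C)C(C)(C)C)C(=O)c2ccc(O[Si](C(C)C)(C(C)C)C(C)C)c(OC)c2)c(OC)c1 | intermediate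
11 | (1R,2S) erythro alcohol | COC(=O)c1ccc(O[C@H]([C@H](O)c2ccc(O[Si](C(C)C)(C(C)C)C(C)C)c(OC)c2)CO[Si](C)(C)C(C)(C)C)c(OC)c1 | intermediate
12 | (1R,2S) bis-TBS ether methyl ester | COC(=O)c1ccc(O[C@H]([C@H](O[Si](C)(C)C(C)(C)C)c2ccc(O[Si](C(C)C)(C(C)C)C(C)C)c(OC)c2)CO[Si](C)(C)C(C)(C)C)c(OC)c1 | intermediate
13 | (1R,2S) bis-TBS ether benzylic alcohol | OCc1ccc(O[C@H]([C@H](O[Si](C)(C)C(C)(C)C)c2ccc(O[Si](C(C)C)(C(C)C)C(C)C)c(OC)c2)CO[Si](C)(C)C(C)(C)C)c(OC)c1 | intermediate
14 | (1R,2S) bis-TBS ether benzylic bromide | BrCc1ccc(O[C@H]([C@H](O[Si](C)(C)C(C)(C)C)c2ccc(O[Si](C(C)C)(C(C)C)C(C)C)c(OC)c2)CO[Si](C)(C)C(C)(C)C)c(OC)c1 | intermediate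
15 | [4-(benzyloxy)-3-methoxyphenyl]methanol | OCc1ccc(OCc2ccccc2)c(OC)c1 | starting material
16 | 4-(benzyloxy)-3-methoxybenzyl bromide | BrCc1ccc(OCc2ccccc2)c(OC)c1 | intermediate
17 | diethyl (S)-malate | CCOC(=O)C[C@H](O)C(=O)OCC | starting material
18 | dilithio alkoxide enolate of 17 | CCOC(O[Li])=C[C@H](O[Li])C(=O)OCC | intermediate (not isolated)
19 | diethyl (2S,3R)-3-[4-(benzyloxy)-3-methoxybenzyl]-2-hydroxysuccinate | CCOC(=O)[C@H](Cc1ccc(OCc2ccccc2)c(OC)c1)[C@H](O)C(=O)OCC | intermediate
20 | (2S,3R)-3-[4-(benzyloxy)-3-methoxybenzyl]-2-hydroxysuccinic acid | OC(=O)[C@H](Cc1ccc(OCc2ccccc2)c(OC)c1)[C@H](O)C(=O)O | intermediate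
21 | (R)-3-[4-(benzyloxy)-3-methoxyphenyl]-2-[(2S,4S)-2-tert-butyl-5-oxo-1,3-dioxolan-4-yl]propanoic acid (tert-butyl cis to the side chain) | CC(C)(C)[C@@H]1OC(=O)[C@H]([C@@H](Cc2ccc(OCc3ccccc3)c(OC)c2)C(=O)O)O1 | intermediate
22 | dilithio carboxylate enolate of 21 | CC(C)(C)[C@@H]1OC(O[Li])=C([C@@H](Cc2ccc(OCc3ccccc3)c(OC)c2)C(=O)O[Li])O1 | intermediate (not isolated)
23 | C4-benzylated (2S,4S)-dioxolanone acid, new benzyl trans to tert-butyl | CC(C)(C)[C@@H]1OC(=O)[C@](Cc2ccc(O[C@H]([C@H](O[Si](C)(C)C(C)(C)C)c3ccc(O[Si](C(C)C)(C(C)C)C(C)C)c(OC)c3)CO[Si](C)(C)C(C)(C)C)c(OC)c2)([C@@H](Cc2ccc(OCc3ccccc3)c(OC)c2)C(=O)O)O1 | intermediate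
24 | (2S,3S)-2,3-dibenzylbutane-1,2,4-triol, ring on the C3 benzyl O-benzylated | OC[C@](Cc1ccc(O[C@H]([C@H](O[Si](C)(C)C(C)(C)C)c2ccc(O[Si](C(C)C)(C(C)C)C(C)C)c(OC)c2)CO[Si](C)(C)C(C)(C)C)c(OC)c1)([C@@H](Cc1ccc(OCc2ccccc2)c(OC)c1)CO)O | intermediate
25 | (2S,3S)-triol with free 4-hydroxy-3-methoxybenzyl group | OC[C@](Cc1ccc(O[C@H]([C@H](O[Si](C)(C)C(C)(C)C)c2ccc(O[Si](C(C)C)(C(C)C)C(C)C)c(OC)c2)CO[Si](C)(C)C(C)(C)C)c(OC)c1)([C@@H](Cc1ccc(O)c(OC)c1)CO)O | intermediate
26 | p-quinone methide of 25 (C2 is the methide carbon) | COC1=CC(=C[C@@H](CO)[C@](O)(CO)Cc2ccc(O[C@H]([C@H](O[Si](C)(C)C(C)(C)C)c3ccc(O[Si](C(C)C)(C(C)C)C(C)C)c(OC)c3)CO[Si](C)(C)C(C)(C)C)c(OC)c2)C=CC1=O | intermediate (not isolated)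
27 | 4-O-TIPS, 7''-O-TBS, 9''-O-TBS ether of the target | COc1cc([C@@H](O[Si](C)(C)C(C)(C)C)[C@H](CO[Si](C)(C)C(C)(C)C)Oc2ccc(C[C@@]3(O)CO[C@H](c4ccc(O)c(OC)c4)[C@H]3CO)cc2OC)ccc1O[Si](C(C)C)(C(C)C)C(C)C | intermediate
28 | target (CNP0350466.2) | COc1cc([C@@H](O)[C@H](CO)Oc2ccc(C[C@@]3(O)CO[C@H](c4ccc(O)c(OC)c4)[C@H]3CO)cc2OC)ccc1O | target

Total step count: 19. Longest linear sequence: 14 steps (from 3: steps 2–10, then 15–19).

Steps most likely to fail

Step 18. The ring closure onto the quinone methide may proceed with poor facial selectivity at C2, or the product phenol may be oxidised further before the starting phenol is consumed. The fallback separates oxidation from ring closure and puts the closure under thermodynamic control. It sets out from 25: oxidation with DDQ in CH2Cl2/MeOH at −20 °C traps the quinone methide with methanol as the benzylic methyl ether F1 (both C2 epimers, with any directly cyclised material). Mild acid (PPTS, CH2Cl2, rt) then ionises the p-hydroxybenzylic ether and lets the C5 hydroxyl close the oxolane reversibly by an SN1 path, which should favour the 2,3-trans isomer. The route is rejoined at 27.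

Step 15. Alkylation of the hindered dianion by the large electron-rich bromide may be slow enough for the enolate to fragment, or the facial selectivity may erode. The fallback moves the control element from the acetal tert-butyl group to the ring substituent of the classical lignan lactone. It sets out from 21: BH3·SMe2 in THF reduces the free carboxylic acid, and TsOH in MeOH then translactonises with loss of pivalaldehyde to the hydroxy lactone F2. Its dianion (LDA, 2.2 equiv, THF/DMPU, −78 °C) is alkylated with 14 anti to the β-arylmethyl group to give the α-benzyl-α-hydroxy lactone F3, which has the same C3 and C4 configuration as 23. LiAlH4 reduction of F3 rejoins the route at 24.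

Step 7. Chelation by the aryl ether oxygen may be too weak, so that open-chain (Felkin) attack competes and the syn alcohol forms. The fallback replaces substrate control by reagent control: 10 is reduced with (R)-Me-CBS oxazaborolidine and BH3·SMe2 in THF at −20 °C, where the aryl group acts as the large substituent and the 7''R alcohol 11 should result. This fallback makes no new compound (F0); it sets out from 10 and returns at 11.

Further compounds
F1 | step 18 | (2S,3S)-triol 25 carrying a methoxy group on C2 (benzylic methyl ether, C2 epimers) | OC[C@](Cc1ccc(O[C@H]([C@H](O[Si](C)(C)C(C)(C)C)c2ccc(O[Si](C(C)C)(C(C)C)C(C)C)c(OC)c2)CO[Si](C)(C)C(C)(C)C)c(OC)c1)([C@@H](C(OC)c1ccc(O)c(OC)c1)CO)O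
F2 | step 15 | (3S,4S)-4-[4-(benzyloxy)-3-methoxybenzyl]-3-hydroxydihydrofuran-2(3H)-one | O=C1OC[C@H](Cc2ccc(OCc3ccccc3)c(OC)c2)[C@@H]1O
F3 | step 15 | α-hydroxy lactone F2 benzylated at the α-carbon with 14, new benzyl trans to the β-arylmethyl group | O=C1OC[C@H](Cc2ccc(OCc3ccccc3)c(OC)c2)[C@@]1(O)Cc1ccc(O[C@H]([C@H](O[Si](C)(C)C(C)(C)C)c2ccc(O[Si](C(C)C)(C(C)C)C(C)C)c(OC)c2)CO[Si](C)(C)C(C)(C)C)c(OC)c1
F0 | step 7 | none | none
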